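**Easy step.** I began with what is easiest to read: how quickly target falls once it has peaked.

| flask | starting material | temperature | remark | time |
|---|---|---|---|---|
| Sunday's | 0.35 M | −1 °C | run made earlier |  |
| Friday's | 1.3 M | 29 °C | run made earlier |  |
| noon | 0.30 M | 25 °C |  | 12 min |
| midnight | 0.30 M | −15 °C |  | 12 min |
| summer | 1.0 M | 25 °C |  | 12 min |
| dawn | 0.30 M | 40 °C |  | 12 min |
| dusk | 1.0 M | 40 °C |  | 12 min |
| autumn | 1.0 M | −15 °C |  | 12 min |

| run | time / min | target / % | starting material / % |
|---|---|---|---|
| Sunday's | 5.00 | 69.7 | 29.2 |
| Sunday's | 15.0 | 75.1 | 22.4 |
| Sunday's | 30.0 | 73.6 | 21.5 |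
| Sunday's | 40.0 | 71.0 | 19.5 |
| Friday's | 1.50 | 68.7 | 18.9 |
| Friday's | 4.00 | 55.2 | 16.3 |
| Friday's | 8.00 | 43.1 | 13.1 |
| Friday's | 12.0 | 36.4 | 12.8 |

(scatter of a reading: 1 percentage point)

1. the flasks by amount of target, in percent of the starting material charged, highest first, at 12 min (noon / midnight / summer / dawn / dusk / autumn)
2. the amount of target, in percent of the starting material charged of the flask you put first, at 12 min
3. the amount of target, in percent of the starting material charged of the flask you put last, at 12 min

- percent here means starting material units held: one target counts as two

In Friday's run target went from 68.7% to 36.4% between 1.50 min and 12.0 min, which these two readings put at a half-life of 11.5 min.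

**Bench rule.** The old rule says a rate doubles for every 10 degrees, and dusk at 40 °C stands about that far above Friday's 29 °C. So I halved the figure to get the loss half-life of target in dusk, the time in which target past its peak halves: 5.73 min. I ignored the weaker charge of dusk and assumed it reaches Friday's first reading at the same time. From there to 12 min is 1.83 half-lives, so my reckoning for dusk was 19.3%.

**The border.** Sunday's readings at 15.0 min and 40.0 min, which differ by little more than their scatter, put the half-life at roughly 309 min, 26.9 times Friday's, where 3 doublings promise 8. Its charge also differs, by a factor of 3.71, so I held the doubling loosely. In 12 min that half-life allows a count of 0.0388, far too few to say anything, and Sunday's target was still rising from 69.7% to 75.1%. So I stopped counting at the cold end and did not use the count for midnight and autumn, which at −15 °C stand colder than Sunday's −1 °C.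

**The forecast.** It noted that “the −15 °C flasks are not quite at equilibrium at 12 min”. It gave the order autumn > midnight > noon > summer > dawn > dusk, with 83% on top (range 76% to 88%) and 27% for dusk at the bottom (range 18% to 35%). That is higher than my count for dusk.

**The result.** The flasks stood in the order autumn > midnight > noon > summer > dawn > dusk, with 83.7% in autumn and 17.1% in dusk.

    starting material + target → side product (k = 0.210 M⁻¹ min⁻¹, Ea = 54.0 kJ mol⁻¹)
    2 starting material ⇌ target (K = 9.50 M⁻¹, k = 4.40 M⁻¹ min⁻¹, Ea = 42.0 kJ mol⁻¹, ΔH = −23.0 kJ mol⁻¹)
    target → over-reaction product (k = 6.70 × 10⁻⁴ min⁻¹, Ea = 106 kJ mol⁻¹)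
    (constants at 25 °C)

**Fast balance.** In dusk at 12.0 min, starting material and target relax towards each other, a pre-equilibrium, with a half-life of 0.110 min, far shorter than the 5.71 min of the slowest mode of the whole flask. Between 6.00 min and 12.0 min target in dusk fell with a half-life of 7.09 min, against my 5.73 min. Counting on with 5.73 min, dusk left until 20 min should hold 6.50% target; it holds 9.79%.

(The data stem from a simulated flask for an exercise; scatter was added.)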